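**Retrosynthetic overview**

1. The target is a trans-(2R,3R)-3-hydroxy-2-(2-hydroxypropan-2-yl)-2,3-dihydrobenzofuran (benzene ring B fused to dihydrofuran ring D) carried on C2 of a 5,7-dihydroxychromone (rings A and C). The last operations are methyl addition to a C2 acetyl group and removal of two O-allyl groups.
2. Key disconnection: ring D is taken apart at C2-C3 and O1-C2, back to an achiral salicylaldehyde on ring B and a one-carbon chiral sulfonium acetonylide. In the forward (4+1) annulation the ring is closed by the phenoxide oxygen O1 attacking C2.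
3. Enabling feature: O1 and C3 of ring D sit on the neighbouring carbons C7a and C3a of ring B, a latent ortho-hydroxybenzaldehyde (O1-C7a=C3a-C3=O). The carbinol carbon on C2 can be carried as a ketone, so C2 is first a stabilised ylide carbon and then an α-keto sulfonium centre open to SN2 attack by O1.
4. The salicylaldehyde comes from ortho-formylation of a 4'-hydroxy-3'-prenylflavone. Its ring C comes from Baker-Venkataraman rearrangement and cyclodehydration of an aryl ester made from 2-hydroxy-4,6-bis(allyloxy)acetophenone and a prenylated benzoic acid (Negishi prenylation).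
5. Order of ring formation: rings A and B are bought, ring C is closed in step 7 and ring D in step 12. The thiolane ring of the chiral sulfide is made separately in step 10.

Key step: step 12

Remark: locants O1, C2, C3, C3a and C7a refer to the 2,3-dihydro-1-benzofuran unit; the target SMILES defines the trans (2R,3R) isomer, and the (2R,5R) sulfide is chosen on the basis of the facial model given in step 12.

**Route**

Step 1
Reactants: 1 2,4,6-trihydroxyacetophenone
Product: 2 1-[2-hydroxy-4,6-bis(prop-2-en-1-yloxy)phenyl]ethan-1-one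
Conditions: allyl bromide (2.1 equiv), K2CO3 (2.2 equiv), acetone, reflux
Reagents that add atoms: allyl bromide C=CCBr
Why: Williamson etherification should stop at the diether because the remaining ortho hydroxyl is hydrogen-bonded to the acetyl carbonyl and is the least nucleophilic.

Step 2
Reactants: 3 methyl 3-bromo-4-hydroxybenzoate
Product: 4 methyl 3-bromo-4-(methoxymethoxy)benzoate
Conditions: MOMCl (1.3 equiv), iPr2NEt (2 equiv), CH2Cl2, 0 °C to rt
Reagents that add atoms: chloromethyl methyl ether COCCl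
Why: Acetal protection of the phenol (O-alkylation) gives a group that is stable to the organozinc and strong-base steps and is removed by the acid of step 7.

Step 3
Reactants: 4 methyl 3-bromo-4-(methoxymethoxy)benzoate
Product: 5 methyl 4-(methoxymethoxy)-3-(3-methylbut-2-en-1-yl)benzoate
Conditions: prenylzinc bromide (1.5 equiv, from prenyl bromide, Zn dust, LiCl, THF, 0 °C), Pd(OAc)2 (2 mol %), 2-dicyclohexylphosphino-2',6'-bis(dimethylamino)biphenyl (CPhos, 4 mol %), THF, rt
Reagents that add atoms: prenyl bromide CC(C)=CCBr, used as prenylzinc bromide CC(C)=CC[Zn]Br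
Why: Negishi cross-coupling (oxidative addition of the aryl bromide to zerovalent palladium, transmetalation, reductive elimination at the unsubstituted allyl terminus) should give the linear prenyl arene, and the ester and acetal tolerate the allylzinc at rt.

Step 4
Reactants: 5 methyl 4-(methoxymethoxy)-3-(3-methylbut-2-en-1-yl)benzoate
Product: 6 4-(methoxymethoxy)-3-(3-methylbut-2-en-1-yl)benzoic acid
Conditions: LiOH·H2O (3 equiv), THF/MeOH/H2O, 40 °C; then 1 M HCl to pH 4 at 0 °C
Reagents that add atoms: lithium hydroxide [Li+].[OH-]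
Why: Ester saponification by acyl substitution; the acetal survives the brief cold acidification.

Step 5
Reactants: 2 1-[2-hydroxy-4,6-bis(prop-2-en-1-yloxy)phenyl]ethan-1-one; 6 4-(methoxymethoxy)-3-(3-methylbut-2-en-1-yl)benzoic acid
Product: 7 2-acetyl-3,5-bis(prop-2-en-1-yloxy)phenyl 4-(methoxymethoxy)-3-(3-methylbut-2-en-1-yl)benzoate
Conditions: DCC (1.2 equiv), DMAP (0.2 equiv), CH2Cl2, rt
Reagents that add atoms: none
Why: Steglich esterification through the N-acylpyridinium ion acylates the chelated phenol without acid, so the acetal and the prenyl group are untouched.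

Step 6
Reactants: 7 2-acetyl-3,5-bis(prop-2-en-1-yloxy)phenyl 4-(methoxymethoxy)-3-(3-methylbut-2-en-1-yl)benzoate
Product: 8 1-[2-hydroxy-4,6-bis(prop-2-en-1-yloxy)phenyl]-3-[4-(methoxymethoxy)-3-(3-methylbut-2-en-1-yl)phenyl]propane-1,3-dione
Conditions: LiN(SiMe3)2 (3 equiv), THF, -78 °C to -10 °C; aq NH4Cl
Reagents that add atoms: none
Why: Baker-Venkataraman rearrangement, in which the acetyl enolate attacks the neighbouring aryl ester through a six-membered transition state and the aroyl group moves from O to C.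

Step 7
Reactants: 8 1-[2-hydroxy-4,6-bis(prop-2-en-1-yloxy)phenyl]-3-[4-(methoxymethoxy)-3-(3-methylbut-2-en-1-yl)phenyl]propane-1,3-dione
Product: 9 2-[4-hydroxy-3-(3-methylbut-2-en-1-yl)phenyl]-5,7-bis(prop-2-en-1-yloxy)-4H-chromen-4-one
Conditions: TsOH·H2O (0.3 equiv), MeOH/THF 3:1, 55 °C
Reagents that add atoms: none
Why: Acid-catalysed cyclodehydration of the ortho-hydroxy 1,3-diketone closes ring C and the same acid transacetalises the MOM ether to methanol, the mild sulfonic acid being chosen so that the prenyl group next to the freed phenol does not cyclise.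

Step 8
Reactants: 9 2-[4-hydroxy-3-(3-methylbut-2-en-1-yl)phenyl]-5,7-bis(prop-2-en-1-yloxy)-4H-chromen-4-one
Product: 10 2-hydroxy-3-(3-methylbut-2-en-1-yl)-5-[4-oxo-5,7-bis(prop-2-en-1-yloxy)-4H-chromen-2-yl]benzaldehyde
Conditions: MgCl2 (3 equiv, anhydrous), Et3N (6 equiv), paraformaldehyde (8 equiv), MeCN, reflux
Reagents that add atoms: formaldehyde (as paraformaldehyde) C=O
Why: Casnati-Skattebøl ortho-formylation, in which the magnesium phenoxide delivers formaldehyde to the only free ortho position and a second formaldehyde accepts hydride; the allyl ethers on ring A leave this as the only phenol.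

Step 9
Reactants: 11 (2S,5S)-hexane-2,5-diol
Product: 12 (2S,5S)-hexane-2,5-diyl dimethanesulfonate
Conditions: MsCl (2.4 equiv), Et3N (3 equiv), CH2Cl2, 0 °C
Reagents that add atoms: methanesulfonyl chloride CS(Cl)(=O)=O
Why: O-sulfonylation activates both secondary alcohols with retention, since no bond to carbon is broken.

Step 10
Reactants: 12 (2S,5S)-hexane-2,5-diyl dimethanesulfonate
Product: 13 (2R,5R)-2,5-dimethylthiolane
Conditions: Na2S·9H2O (1.2 equiv), DMSO, rt to 50 °C; distillation
Reagents that add atoms: sodium sulfide [Na+].[Na+].[S-2]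
Why: Double SN2 displacement (intermolecular, then 5-exo-tet ring closure), each with inversion, converts the (2S,5S) dimesylate into the C2-symmetric (2R,5R) sulfide.

Step 11
Reactants: 13 (2R,5R)-2,5-dimethylthiolane
Product: 14 (2R,5R)-2,5-dimethyl-1-(2-oxopropyl)thiolan-1-ium bromide
Conditions: bromoacetone (1.2 equiv), acetone, rt, dark; filtration of the salt
Reagents that add atoms: bromoacetone CC(=O)CBr
Why: S-alkylation of the sulfide by the α-halo ketone (SN2); the two sulfur lone pairs are equivalent by C2 symmetry, so a single sulfonium salt forms.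

Step 12
Reactants: 10 2-hydroxy-3-(3-methylbut-2-en-1-yl)-5-[4-oxo-5,7-bis(prop-2-en-1-yloxy)-4H-chromen-2-yl]benzaldehyde; 14 (2R,5R)-2,5-dimethyl-1-(2-oxopropyl)thiolan-1-ium bromide
Product: 17 2-[(2R,3R)-2-acetyl-3-hydroxy-7-(3-methylbut-2-en-1-yl)-2,3-dihydro-1-benzofuran-5-yl]-5,7-bis(prop-2-en-1-yloxy)-4H-chromen-4-one, via sulfonium acetonylide 15 (not isolated), via phenoxide sulfonium zwitterion 16 (not isolated)
Conditions: (i) 14 (1.3 equiv), saturated aq K2CO3/CH2Cl2, 0 °C, organic layer separated and dried (Na2SO4); (ii) ylide solution added to 10, CH2Cl2, -20 °C to 0 °C; pH 7 phosphate buffer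
Reagents that add atoms: none
Why: Proposed new method: a formal (4+1) annulation in which the ylide carbon of 15 adds to the aldehyde of 10, the ortho phenol hands its proton to the new alkoxide to give zwitterion 16, and the phenoxide O1 then displaces the thiolane from C2 by SN2, closing ring D in the 5-exo-tet mode with inversion at C2. The closest known reactions are the sulfonium and ammonium ylide (4+1) annulations of ortho-quinone methides and salicyl imines to trans-2,3-dihydrobenzofurans, the sulfoxonium methylide route from salicylaldehydes to 2,3-dihydro-1-benzofuran-3-ols, and chiral-sulfide Corey-Chaykovsky epoxidation. C2 is controlled by the C2-symmetric thiolanium: the ring methyl cis to the S-C bond shields one face of the ylide carbon, so the (2S) adducts, formed on the open face in the sense known for benzylide epoxidation with this sulfide, should be both kinetically preferred and the less crowded members of the adduct pool, and inversion in the closure turns (2S) into (2R). C3 is controlled relative to C2: addition of a carbonyl-stabilised ylide is reversible, so the C3 epimers interconvert through the free partners, and the (2S,3R) adduct, which places acetyl and hydroxyl trans on the forming ring, should close fastest, so the mixture funnels into the trans product. The step needs C-attack at the aldehyde rather than O-alkylation of the phenol or attack on the chromone enone; proton transfer from the phenol to the ylide is reversible and only returns the hindered sulfonium salt, which should alkylate oxygen slowly at low temperature, whereas the hydrogen-bonded aldehyde is the most electrophilic carbon and its adduct is drained irreversibly by ring closure. The neutral quench at 0 °C protects the base-labile C2-H and the β-hydroxy ketone from epimerisation and elimination.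

Step 13
Reactants: 17 2-[(2R,3R)-2-acetyl-3-hydroxy-7-(3-methylbut-2-en-1-yl)-2,3-dihydro-1-benzofuran-5-yl]-5,7-bis(prop-2-en-1-yloxy)-4H-chromen-4-one
Product: 18 2-[(2R,3R)-3-hydroxy-2-(2-hydroxypropan-2-yl)-7-(3-methylbut-2-en-1-yl)-2,3-dihydro-1-benzofuran-5-yl]-5,7-bis(prop-2-en-1-yloxy)-4H-chromen-4-one
Conditions: MeMgBr (4 equiv), CeCl3 (4 equiv, anhydrous), THF, -78 °C; aq NH4Cl
Reagents that add atoms: methylmagnesium bromide C[Mg]Br
Why: Organocerium 1,2-addition to the α-oxygenated methyl ketone, which is far more electrophilic than the vinylogous-ester carbonyl of the chromone; the weakly basic reagent should suppress enolisation, retro-aldol and elimination, and no new stereocentre arises because the carbinol carbon carries two methyl groups.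

Step 14
Reactants: 18 2-[(2R,3R)-3-hydroxy-2-(2-hydroxypropan-2-yl)-7-(3-methylbut-2-en-1-yl)-2,3-dihydro-1-benzofuran-5-yl]-5,7-bis(prop-2-en-1-yloxy)-4H-chromen-4-one
Product: 19 5,7-dihydroxy-2-[(2R,3R)-3-hydroxy-2-(2-hydroxypropan-2-yl)-7-(3-methylbut-2-en-1-yl)-2,3-dihydro-1-benzofuran-5-yl]-4H-chromen-4-one
Conditions: Pd(PPh3)4 (5 mol %), morpholine (10 equiv), THF, rt
Reagents that add atoms: none
Why: Tsuji-Trost deallylation, in which zerovalent palladium ionises the two aryl allyl ethers to π-allyl complexes that morpholine captures; the neutral conditions spare the acid-labile benzylic alcohol and the C-prenyl group has no leaving group.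

**Compound list**

1 | 2,4,6-trihydroxyacetophenone | CC(=O)c1c(O)cc(O)cc1O | starting material
2 | 1-[2-hydroxy-4,6-bis(prop-2-en-1-yloxy)phenyl]ethan-1-one | CC(=O)c1c(O)cc(OCC=C)cc1OCC=C | intermediate
3 | methyl 3-bromo-4-hydroxybenzoate | COC(=O)c1ccc(O)c(Br)c1 | starting material
4 | methyl 3-bromo-4-(methoxymethoxy)benzoate | COC(=O)c1ccc(OCOC)c(Br)c1 | intermediate
5 | methyl 4-(methoxymethoxy)-3-(3-methylbut-2-en-1-yl)benzoate | COC(=O)c1ccc(OCOC)c(CC=C(C)C)c1 | intermediate
6 | 4-(methoxymethoxy)-3-(3-methylbut-2-en-1-yl)benzoic acid | OC(=O)c1ccc(OCOC)c(CC=C(C)C)c1 | intermediate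
7 | 2-acetyl-3,5-bis(prop-2-en-1-yloxy)phenyl 4-(methoxymethoxy)-3-(3-methylbut-2-en-1-yl)benzoate | CC(=O)c1c(OC(=O)c2ccc(OCOC)c(CC=C(C)C)c2)cc(OCC=C)cc1OCC=C | intermediate
8 | 1-[2-hydroxy-4,6-bis(prop-2-en-1-yloxy)phenyl]-3-[4-(methoxymethoxy)-3-(3-methylbut-2-en-1-yl)phenyl]propane-1,3-dione | O=C(CC(=O)c1ccc(OCOC)c(CC=C(C)C)c1)c1c(O)cc(OCC=C)cc1OCC=C | intermediate
9 | 2-[4-hydroxy-3-(3-methylbut-2-en-1-yl)phenyl]-5,7-bis(prop-2-en-1-yloxy)-4H-chromen-4-one | CC(C)=CCc1cc(-c2cc(=O)c3c(OCC=C)cc(OCC=C)cc3o2)ccc1O | intermediate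
10 | 2-hydroxy-3-(3-methylbut-2-en-1-yl)-5-[4-oxo-5,7-bis(prop-2-en-1-yloxy)-4H-chromen-2-yl]benzaldehyde | CC(C)=CCc1cc(-c2cc(=O)c3c(OCC=C)cc(OCC=C)cc3o2)cc(C=O)c1O | intermediate
11 | (2S,5S)-hexane-2,5-diol | C[C@H](O)CC[C@H](C)O | starting material
12 | (2S,5S)-hexane-2,5-diyl dimethanesulfonate | C[C@H](OS(C)(=O)=O)CC[C@H](C)OS(C)(=O)=O | intermediate
13 | (2R,5R)-2,5-dimethylthiolane | C[C@@H]1CC[C@@H](C)S1 | intermediate
14 | (2R,5R)-2,5-dimethyl-1-(2-oxopropyl)thiolan-1-ium bromide | C[C@@H]1CC[C@@H](C)[S+]1CC(C)=O.[Br-] | intermediate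
15 | 1-[(2R,5R)-2,5-dimethylthiolan-1-ium-1-yl]-2-oxopropan-1-ide (sulfonium acetonylide) | C[C@@H]1CC[C@@H](C)[S+]1[CH-]C(C)=O | intermediate (not isolated)
16 | 2-{(1R,2S)-2-[(2R,5R)-2,5-dimethylthiolan-1-ium-1-yl]-1-hydroxy-3-oxobutyl}-6-(3-methylbut-2-en-1-yl)-4-[4-oxo-5,7-bis(prop-2-en-1-yloxy)-4H-chromen-2-yl]phenolate (phenoxide sulfonium zwitterion) | CC(C)=CCc1cc(-c2cc(=O)c3c(OCC=C)cc(OCC=C)cc3o2)cc([C@@H](O)[C@@H](C(C)=O)[S+]2[C@H](C)CC[C@H]2C)c1[O-] | intermediate (not isolated)
17 | 2-[(2R,3R)-2-acetyl-3-hydroxy-7-(3-methylbut-2-en-1-yl)-2,3-dihydro-1-benzofuran-5-yl]-5,7-bis(prop-2-en-1-yloxy)-4H-chromen-4-one | CC(C)=CCc1cc(-c2cc(=O)c3c(OCC=C)cc(OCC=C)cc3o2)cc2c1O[C@@H](C(C)=O)[C@@H]2O | intermediate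
18 | 2-[(2R,3R)-3-hydroxy-2-(2-hydroxypropan-2-yl)-7-(3-methylbut-2-en-1-yl)-2,3-dihydro-1-benzofuran-5-yl]-5,7-bis(prop-2-en-1-yloxy)-4H-chromen-4-one | CC(C)=CCc1cc(-c2cc(=O)c3c(OCC=C)cc(OCC=C)cc3o2)cc2c1O[C@@H](C(C)(C)O)[C@@H]2O | intermediate
19 | 5,7-dihydroxy-2-[(2R,3R)-3-hydroxy-2-(2-hydroxypropan-2-yl)-7-(3-methylbut-2-en-1-yl)-2,3-dihydro-1-benzofuran-5-yl]-4H-chromen-4-one | CC(C)=CCc1cc(-c2cc(=O)c3c(O)cc(O)cc3o2)cc2c1O[C@@H](C(C)(C)O)[C@@H]2O | target

**Step count and risks**

Total step count: 14. Longest linear sequence: 10 steps (steps 2 to 8, then 12 to 14, from compound 3).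

Steps most likely to fail:

Step 12 (proposed new method). What may go wrong: O-alkylation of the phenol by sulfonium salt regenerated through proton transfer, weak or reversed facial control at C2, incomplete selection of the trans ring closure, and base-induced epimerisation at C2 or elimination of water to the benzofuran. The fallback uses known chemistry, with an auxiliary-controlled aldol followed by the same O1-C2 closure; it sets out from 10 and returns at 17. Silylation of 10 (TBSCl, imidazole, DMF) should give 2-[(tert-butyldimethylsilyl)oxy]-3-(3-methylbut-2-en-1-yl)-5-[4-oxo-5,7-bis(prop-2-en-1-yloxy)-4H-chromen-2-yl]benzaldehyde (F1). An Evans syn aldol of F1 with the dibutylboron enolate of commercial (4S)-4-benzyl-3-(chloroacetyl)-1,3-oxazolidin-2-one (Bu2BOTf, iPr2NEt, CH2Cl2, -78 °C) should give the chlorohydrin imide (4S)-4-benzyl-3-[(2S,3R)-3-{2-[(tert-butyldimethylsilyl)oxy]-3-(3-methylbut-2-en-1-yl)-5-[4-oxo-5,7-bis(prop-2-en-1-yloxy)-4H-chromen-2-yl]phenyl}-2-chloro-3-hydroxypropanoyl]-1,3-oxazolidin-2-one (F2). Bu4NF in THF at 0 °C should free the phenoxide of F2, which displaces chloride with inversion (5-exo-tet) to give the trans imide (4S)-4-benzyl-3-{[(2R,3R)-3-hydroxy-7-(3-methylbut-2-en-1-yl)-5-[4-oxo-5,7-bis(prop-2-en-1-yloxy)-4H-chromen-2-yl]-2,3-dihydro-1-benzofuran-2-yl]carbonyl}-1,3-oxazolidin-2-one (F3). Transamidation of F3 with AlMe3 and MeNHOMe·HCl should give the Weinreb amide (2R,3R)-3-hydroxy-N-methoxy-N-methyl-7-(3-methylbut-2-en-1-yl)-5-[4-oxo-5,7-bis(prop-2-en-1-yloxy)-4H-chromen-2-yl]-2,3-dihydro-1-benzofuran-2-carboxamide (F4), and MeMgBr at -40 °C should then convert F4 into ketone 17.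

Step 13. What may go wrong: retro-aldol opening or β-elimination of the free β-hydroxy ketone under the basic reagent, and competing addition to the chromone carbonyl. The fallback is a protecting-group detour that removes the free aldol hydroxyl; it sets out from 17 and returns at 18. TESCl and imidazole in DMF at 0 °C should give 2-[(2R,3R)-2-acetyl-7-(3-methylbut-2-en-1-yl)-3-[(triethylsilyl)oxy]-2,3-dihydro-1-benzofuran-5-yl]-5,7-bis(prop-2-en-1-yloxy)-4H-chromen-4-one (F5). MeLi with CeCl3 in THF at -78 °C should convert F5 into 2-[(2R,3R)-2-(2-hydroxypropan-2-yl)-7-(3-methylbut-2-en-1-yl)-3-[(triethylsilyl)oxy]-2,3-dihydro-1-benzofuran-5-yl]-5,7-bis(prop-2-en-1-yloxy)-4H-chromen-4-one (F6), and Bu4NF buffered with AcOH should release 18 from F6.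

Step 8. What may go wrong: low conversion of the electron-poor magnesium phenoxide, or Prins-type attack of formaldehyde on the prenyl and allyl alkenes. The fallback is a templated hydroxymethylation followed by oxidation; it sets out from 9 and returns at 10. PhB(OH)2, paraformaldehyde and catalytic propanoic acid in toluene at reflux with water removal should give 2-[8-(3-methylbut-2-en-1-yl)-2-phenyl-4H-1,3,2-benzodioxaborinin-6-yl]-5,7-bis(prop-2-en-1-yloxy)-4H-chromen-4-one (F7). Exchange of F7 with propane-1,3-diol should free 2-[4-hydroxy-3-(hydroxymethyl)-5-(3-methylbut-2-en-1-yl)phenyl]-5,7-bis(prop-2-en-1-yloxy)-4H-chromen-4-one (F8), and MnO2 in CH2Cl2 should oxidise the benzylic alcohol of F8 to 10.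

Further compounds
F1 | step 12 | 2-[(tert-butyldimethylsilyl)oxy]-3-(3-methylbut-2-en-1-yl)-5-[4-oxo-5,7-bis(prop-2-en-1-yloxy)-4H-chromen-2-yl]benzaldehyde | CC(C)=CCc1cc(-c2cc(=O)c3c(OCC=C)cc(OCC=C)cc3o2)cc(C=O)c1O[Si](C)(C)C(C)(C)C
F2 | step 12 | (4S)-4-benzyl-3-[(2S,3R)-3-{2-[(tert-butyldimethylsilyl)oxy]-3-(3-methylbut-2-en-1-yl)-5-[4-oxo-5,7-bis(prop-2-en-1-yloxy)-4H-chromen-2-yl]phenyl}-2-chloro-3-hydroxypropanoyl]-1,3-oxazolidin-2-one | CC(C)=CCc1cc(-c2cc(=O)c3c(OCC=C)cc(OCC=C)cc3o2)cc([C@@H](O)[C@H](Cl)C(=O)N2[C@@H](Cc3ccccc3)COC2=O)c1O[Si](C)(C)C(C)(C)C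
F3 | step 12 | (4S)-4-benzyl-3-{[(2R,3R)-3-hydroxy-7-(3-methylbut-2-en-1-yl)-5-[4-oxo-5,7-bis(prop-2-en-1-yloxy)-4H-chromen-2-yl]-2,3-dihydro-1-benzofuran-2-yl]carbonyl}-1,3-oxazolidin-2-one | CC(C)=CCc1cc(-c2cc(=O)c3c(OCC=C)cc(OCC=C)cc3o2)cc2c1O[C@@H](C(=O)N1[C@@H](Cc3ccccc3)COC1=O)[C@@H]2O
F4 | step 12 | (2R,3R)-3-hydroxy-N-methoxy-N-methyl-7-(3-methylbut-2-en-1-yl)-5-[4-oxo-5,7-bis(prop-2-en-1-yloxy)-4H-chromen-2-yl]-2,3-dihydro-1-benzofuran-2-carboxamide | CC(C)=CCc1cc(-c2cc(=O)c3c(OCC=C)cc(OCC=C)cc3o2)cc2c1O[C@@H](C(=O)N(C)OC)[C@@H]2O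
F5 | step 13 | 2-[(2R,3R)-2-acetyl-7-(3-methylbut-2-en-1-yl)-3-[(triethylsilyl)oxy]-2,3-dihydro-1-benzofuran-5-yl]-5,7-bis(prop-2-en-1-yloxy)-4H-chromen-4-one | CC(C)=CCc1cc(-c2cc(=O)c3c(OCC=C)cc(OCC=C)cc3o2)cc2c1O[C@@H](C(C)=O)[C@@H]2O[Si](CC)(CC)CC
F6 | step 13 | 2-[(2R,3R)-2-(2-hydroxypropan-2-yl)-7-(3-methylbut-2-en-1-yl)-3-[(triethylsilyl)oxy]-2,3-dihydro-1-benzofuran-5-yl]-5,7-bis(prop-2-en-1-yloxy)-4H-chromen-4-one | CC(C)=CCc1cc(-c2cc(=O)c3c(OCC=C)cc(OCC=C)cc3o2)cc2c1O[C@@H](C(C)(C)O)[C@@H]2O[Si](CC)(CC)CC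
F7 | step 8 | 2-[8-(3-methylbut-2-en-1-yl)-2-phenyl-4H-1,3,2-benzodioxaborinin-6-yl]-5,7-bis(prop-2-en-1-yloxy)-4H-chromen-4-one | CC(C)=CCc1cc(-c2cc(=O)c3c(OCC=C)cc(OCC=C)cc3o2)cc2COB(c3ccccc3)Oc12
F8 | step 8 | 2-[4-hydroxy-3-(hydroxymethyl)-5-(3-methylbut-2-en-1-yl)phenyl]-5,7-bis(prop-2-en-1-yloxy)-4H-chromen-4-one | CC(C)=CCc1cc(-c2cc(=O)c3c(OCC=C)cc(OCC=C)cc3o2)cc(CO)c1O
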